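**Retrosynthetic overview**
1. Feature: in ring A of the 7-methoxyflavone half (unit 1, unprimed atoms), O1 on C8a, the C4 carbonyl on C4a and the C5 oxygen sit on three neighbouring carbons, and the C7 methoxy group is para to C4a. A 3,5-dialkoxybenzyne gives this array when it takes an oxygen nucleophile at its distal carbon and an acyl group at its proximal carbon.
2. Endgame: six aryl ethers (five benzyl, the chelated 5-methyl) are cleaved last. Ring C of unit 1 is opened at O1–C2 and C2–C3 (cyclodehydration, Baker–Venkataraman shift) to a 2-hydroxydeoxybenzoin and 4-(benzyloxy)benzoyl chloride.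
3. Key disconnection: C8a–O1 and C4a–C4 of the deoxybenzoin. This leads to 3,5-dimethoxybenzyne (from its 2-silylaryl triflate, three steps from 3,5-dimethoxyphenol) and tetra-O-benzylluteolin-6-ylacetic acid.
4. The acid: commercial luteolin supplies all rings of unit 2 (double-primed atoms). The C6″ side chain (future C3 and C4 of unit 1) comes from Claisen rearrangement of the 5-O-allyl ether, which can reach only C6″, followed by oxidative cleavage.
5. Ring order: all arene rings and the luteolin pyranone are bought, and ring C of unit 1 is the only ring formed (step 13). Benzyl ethers are used because they tolerate the free acid, CsF at 125 °C and the acid-catalysed closure, and they are cleaved by BCl3 together with the 5-methyl ether.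

Key step: step 10

Remark: the target string holds no stereodescriptor, so the hindered C3–C6″ biaryl axis is left uncontrolled (racemic if rotation is slow); luteolin is taken as an article of commerce.

**Route**

Step 1
Reactants: 1 luteolin
Product: 2 7,3',4'-tri-O-benzylluteolin (5-OH free)
Conditions: BnBr (3.3 equiv), K2CO3, DMF, rt
Reagents that add atoms: benzyl bromide, BrCc1ccccc1
Why: Williamson etherification; the 5-OH is hydrogen-bonded to the C4 carbonyl and is the least acidic and least nucleophilic phenol, so a mild base and three equivalents of halide should stop at the tribenzyl ether.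

Step 2
Reactants: 2 7,3',4'-tri-O-benzylluteolin; 3 allyl bromide
Product: 4 5-O-allyl-7,3',4'-tri-O-benzylluteolin
Conditions: K2CO3, DMF, 60 °C
Reagents that add atoms: none
Why: Williamson etherification under more forcing conditions; the chelated 5-OH is the only nucleophile left and the reactive allylic halide should alkylate it on warming.

Step 3
Reactants: 4 5-O-allyl-7,3',4'-tri-O-benzylluteolin
Product: 6 6-allyl-7,3',4'-tri-O-benzylluteolin (5-OH free), via C6-allyl dienone 5 (not isolated)
Conditions: PhNEt2, 200 °C, Ar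
Reagents that add atoms: none
Why: Aromatic Claisen rearrangement; the [3,3] shift can reach only C6 because the other ortho position of C5 is the ring-fusion carbon C4a, and the racemic dienone tautomerises at once to the chelated phenol, which forestalls a Cope shift to C8.

Step 4
Reactants: 6 6-allyl-7,3',4'-tri-O-benzylluteolin
Product: 7 6-allyl-5,7,3',4'-tetra-O-benzylluteolin
Conditions: BnBr, K2CO3, KI (cat.), DMF, 70 °C
Reagents that add atoms: benzyl bromide, BrCc1ccccc1
Why: Williamson etherification with iodide catalysis overcomes chelation and the flanking allyl group; capping this last phenol leaves the later carboxylate as the only nucleophile offered to the aryne.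

Step 5
Reactants: 7 6-allyl-5,7,3',4'-tetra-O-benzylluteolin
Product: 9 (5,7,3',4'-tetra-O-benzylluteolin-6-yl)acetaldehyde, via vicinal diol 8 (not isolated)
Conditions: OsO4 (2 mol %), NaIO4 (4 equiv), 2,6-lutidine, 1,4-dioxane–H2O 3:1, rt
Reagents that add atoms: osmium tetroxide, O=[Os](=O)(=O)=O (delivers the oxygen); sodium periodate, [Na+].[O-]I(=O)(=O)=O (replenishes it)
Why: Lemieux–Johnson cleavage; the terminal monosubstituted alkene is dihydroxylated far faster than the electron-poor trisubstituted C2=C3 bond of the pyranone, periodate cleaves the racemic diol in the same flask, and lutidine suppresses over-oxidation.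

Step 6
Reactants: 9 (5,7,3',4'-tetra-O-benzylluteolin-6-yl)acetaldehyde
Product: 10 (5,7,3',4'-tetra-O-benzylluteolin-6-yl)acetic acid
Conditions: NaClO2, NaH2PO4, 2-methyl-2-butene (large excess), THF–t-BuOH–H2O, 0 °C → rt
Reagents that add atoms: sodium chlorite, [Na+].[O-]Cl=O
Why: Pinnick oxidation converts the enolisable arylacetaldehyde to the acid at mildly acidic pH without epimerisable or oxidisable sites being touched, and the alkene scavenger removes hypochlorous acid before it can chlorinate C8 of the electron-rich ring.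

Step 7
Reactants: 11 3,5-dimethoxyphenol
Product: 12 2-bromo-3,5-dimethoxyphenol
Conditions: NBS (1.0 equiv), CH2Cl2, −78 °C → rt
Reagents that add atoms: N-bromosuccinimide, O=C1CCC(=O)N1Br
Why: Electrophilic aromatic bromination; at low temperature one equivalent of NBS should prefer the position ortho to the hydroxyl and para to a methoxy group over C4, which is shielded by two methoxy groups, and any 4-bromo isomer is removed by chromatography.

Step 8
Reactants: 12 2-bromo-3,5-dimethoxyphenol
Product: 13 (2-bromo-3,5-dimethoxyphenoxy)trimethylsilane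
Conditions: (Me3Si)2NH, THF, reflux; volatiles removed in vacuo
Reagents that add atoms: hexamethyldisilazane, C[Si](C)(C)N[Si](C)(C)C
Why: O-silylation of a phenol with a silazane is driven by loss of ammonia and gives the silyl ether clean enough for direct metalation.

Step 9
Reactants: 13 (2-bromo-3,5-dimethoxyphenoxy)trimethylsilane
Product: 15 3,5-dimethoxy-2-(trimethylsilyl)phenyl trifluoromethanesulfonate, via lithium silylphenoxide 14 (not isolated)
Conditions: n-BuLi, THF, −100 → −78 °C; then Tf2O, −100 → −78 °C
Reagents that add atoms: trifluoromethanesulfonic anhydride, O=S(=O)(OS(=O)(=O)C(F)(F)F)C(F)(F)F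
Why: Bromine–lithium exchange triggers a retro-Brook O→C silyl shift that places silicon exactly where bromine stood, and the liberated phenoxide is sulfonylated in the same flask, which is the standard entry to ortho-silylaryl triflates.

Step 10
Reactants: 10 (5,7,3',4'-tetra-O-benzylluteolin-6-yl)acetic acid; 15 3,5-dimethoxy-2-(trimethylsilyl)phenyl trifluoromethanesulfonate (1.5–2 equiv)
Product: 17 1-(2-hydroxy-4,6-dimethoxyphenyl)-2-(5,7,3',4'-tetra-O-benzylluteolin-6-yl)ethanone, via 3,5-dimethoxybenzyne 16 (not isolated)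
Conditions: CsF (4 equiv), THF, 125 °C (sealed tube); aq. NH4Cl work-up
Reagents that add atoms: none
Why: Fluoride strips the silyl group of 15 and triflate departs, so 3,5-dimethoxybenzyne 16 is released slowly from sparingly soluble CsF while 10 is present as its cesium carboxylate. The carboxylate oxygen adds to the aryne carbon remote from the flanking methoxy group (future C8a), the resulting aryl anion on future C4a is stabilised by the adjacent C–O dipole and attacks the ester carbonyl, and the strained four-membered alkoxide opens to the ketone phenoxide, so C8a–O1 and C4a–C4 form in one operation. The closest known reaction type is the fluoride-triggered insertion of arynes into the acyl–oxygen bond of carboxylic acids to give ortho-hydroxyaryl ketones, an intermolecular relative of the anionic ortho-Fries rearrangement. No ring is closed and no stereocentre is created. Regioselectivity is secured by the methoxy group next to the triple bond, which distorts the aryne and sends nucleophiles to the distal carbon, while the second methoxy group further round the ring has only a minor influence. Chemoselectivity, meaning acyl capture rather than protonation of the aryl anion and no rival nucleophile, is served by the aprotic, weakly polar medium at high temperature and by every phenol of 10 being a benzyl ether.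

Step 11
Reactants: 18 4-(benzyloxy)benzoic acid
Product: 19 4-(benzyloxy)benzoyl chloride
Conditions: (COCl)2, DMF (cat.), CH2Cl2, 0 °C → rt
Reagents that add atoms: oxalyl chloride, O=C(Cl)C(=O)Cl
Why: Acid chloride formation through the catalytic chloroiminium (Vilsmeier-type) species proceeds at room temperature with only gaseous by-products, and the benzyl ether is inert to it.

Step 12
Reactants: 17 1-(2-hydroxy-4,6-dimethoxyphenyl)-2-(5,7,3',4'-tetra-O-benzylluteolin-6-yl)ethanone; 19 4-(benzyloxy)benzoyl chloride
Product: 20 3,5-dimethoxy-2-[(5,7,3',4'-tetra-O-benzylluteolin-6-yl)acetyl]phenyl 4-(benzyloxy)benzoate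
Conditions: Et3N, DMAP (cat.), CH2Cl2, 0 °C → rt
Reagents that add atoms: none
Why: DMAP-catalysed O-acylation; the acylpyridinium ion is electrophilic enough for the hydrogen-bonded phenol, which is the only hydroxyl group in the molecule.

Step 13
Reactants: 20 3,5-dimethoxy-2-[(5,7,3',4'-tetra-O-benzylluteolin-6-yl)acetyl]phenyl 4-(benzyloxy)benzoate
Product: 22 2-[4-(benzyloxy)phenyl]-5,7-dimethoxy-3-(5,7,3',4'-tetra-O-benzylluteolin-6-yl)-4H-chromen-4-one, via triaryl 1,3-diketone 21 (not isolated)
Conditions: LiN(SiMe3)2 (3 equiv), THF, −20 °C → rt; AcOH quench, solvent exchange; p-TsOH·H2O (cat.), toluene, 90 °C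
Reagents that add atoms: none
Why: Baker–Venkataraman rearrangement followed by cyclodehydration; the doubly activated benzylic CH2 is deprotonated by the non-nucleophilic amide and its enolate takes the aroyl group through a six-membered transition state (C2–C3 bond), after which acid promotes 6-exo-trig addition of the freed phenol to the aroyl carbonyl (O1–C2 bond) and loss of water, which erases the labile stereocentre of 21 while the benzyl ethers persist.

Step 14
Reactants: 22 2-[4-(benzyloxy)phenyl]-5,7-dimethoxy-3-(5,7,3',4'-tetra-O-benzylluteolin-6-yl)-4H-chromen-4-one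
Product: 23 CNP0200311.0, 5-hydroxy-2-(4-hydroxyphenyl)-7-methoxy-3-(luteolin-6-yl)-4H-chromen-4-one
Conditions: BCl3 (excess, 1 M in CH2Cl2), pentamethylbenzene, CH2Cl2, −78 °C → rt; then MeOH–H2O
Reagents that add atoms: none
Why: Lewis-acid ether cleavage; BCl3 ionises aryl benzyl ethers already at −78 °C while pentamethylbenzene traps the benzyl cations before they can C-benzylate the electron-rich rings, on warming the boron held between the C4 carbonyl and the C5 oxygen cleaves that methyl ether whereas the unchelated 7-methyl ether is inert to BCl3, and the low temperature avoids a Wessely–Moser ring opening that could move the linkage from C6″ to C8″.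

**Compound list**
1 | luteolin | O=c1cc(-c2ccc(O)c(O)c2)oc2cc(O)cc(O)c12 | starting material
2 | 7,3',4'-tri-O-benzylluteolin | O=c1cc(-c2ccc(OCc3ccccc3)c(OCc3ccccc3)c2)oc2cc(OCc3ccccc3)cc(O)c12 | intermediate
3 | allyl bromide | C=CCBr | starting material
4 | 5-O-allyl-7,3',4'-tri-O-benzylluteolin | C=CCOc1cc(OCc2ccccc2)cc2oc(-c3ccc(OCc4ccccc4)c(OCc4ccccc4)c3)cc(=O)c12 | intermediate
5 | C6-allyl cyclohexadienone tautomer (racemic, not isolated) | C=CCC1C(=O)C2=C(C=C1OCc1ccccc1)OC(c1ccc(OCc3ccccc3)c(OCc3ccccc3)c1)=CC2=O | intermediate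
6 | 6-allyl-7,3',4'-tri-O-benzylluteolin | C=CCc1c(OCc2ccccc2)cc2oc(-c3ccc(OCc4ccccc4)c(OCc4ccccc4)c3)cc(=O)c2c1O | intermediate
7 | 6-allyl-5,7,3',4'-tetra-O-benzylluteolin | C=CCc1c(OCc2ccccc2)cc2oc(-c3ccc(OCc4ccccc4)c(OCc4ccccc4)c3)cc(=O)c2c1OCc1ccccc1 | intermediate
8 | 6-(2,3-dihydroxypropyl)-5,7,3',4'-tetra-O-benzylluteolin (racemic, not isolated) | OCC(O)Cc1c(OCc2ccccc2)cc2oc(-c3ccc(OCc4ccccc4)c(OCc4ccccc4)c3)cc(=O)c2c1OCc1ccccc1 | intermediate
9 | (5,7,3',4'-tetra-O-benzylluteolin-6-yl)acetaldehyde | O=CCc1c(OCc2ccccc2)cc2oc(-c3ccc(OCc4ccccc4)c(OCc4ccccc4)c3)cc(=O)c2c1OCc1ccccc1 | intermediate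
10 | (5,7,3',4'-tetra-O-benzylluteolin-6-yl)acetic acid | O=C(O)Cc1c(OCc2ccccc2)cc2oc(-c3ccc(OCc4ccccc4)c(OCc4ccccc4)c3)cc(=O)c2c1OCc1ccccc1 | intermediate
11 | 3,5-dimethoxyphenol | COc1cc(O)cc(OC)c1 | starting material
12 | 2-bromo-3,5-dimethoxyphenol | COc1cc(O)c(Br)c(OC)c1 | intermediate
13 | (2-bromo-3,5-dimethoxyphenoxy)trimethylsilane | COc1cc(O[Si](C)(C)C)c(Br)c(OC)c1 | intermediate
14 | lithium 3,5-dimethoxy-2-(trimethylsilyl)phenolate (not isolated) | [Li+].COc1cc([O-])c([Si](C)(C)C)c(OC)c1 | intermediate
15 | 3,5-dimethoxy-2-(trimethylsilyl)phenyl trifluoromethanesulfonate | COc1cc(OC)c([Si](C)(C)C)c(OS(=O)(=O)C(F)(F)F)c1 | intermediate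
16 | 3,5-dimethoxybenzyne (not isolated) | COC1=CC(OC)=CC#C1 | intermediate
17 | 1-(2-hydroxy-4,6-dimethoxyphenyl)-2-(5,7,3',4'-tetra-O-benzylluteolin-6-yl)ethanone | COc1cc(O)c(C(=O)Cc2c(OCc3ccccc3)cc3oc(-c4ccc(OCc5ccccc5)c(OCc5ccccc5)c4)cc(=O)c3c2OCc2ccccc2)c(OC)c1 | intermediate
18 | 4-(benzyloxy)benzoic acid | O=C(O)c1ccc(OCc2ccccc2)cc1 | starting material
19 | 4-(benzyloxy)benzoyl chloride | O=C(Cl)c1ccc(OCc2ccccc2)cc1 | intermediate
20 | 3,5-dimethoxy-2-[(5,7,3',4'-tetra-O-benzylluteolin-6-yl)acetyl]phenyl 4-(benzyloxy)benzoate | COc1cc(OC(=O)c2ccc(OCc3ccccc3)cc2)c(C(=O)Cc2c(OCc3ccccc3)cc3oc(-c4ccc(OCc5ccccc5)c(OCc5ccccc5)c4)cc(=O)c3c2OCc2ccccc2)c(OC)c1 | intermediate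
21 | 1-[4-(benzyloxy)phenyl]-3-(2-hydroxy-4,6-dimethoxyphenyl)-2-(5,7,3',4'-tetra-O-benzylluteolin-6-yl)propane-1,3-dione (racemic, labile, not isolated) | COc1cc(O)c(C(=O)C(C(=O)c2ccc(OCc3ccccc3)cc2)c2c(OCc3ccccc3)cc3oc(-c4ccc(OCc5ccccc5)c(OCc5ccccc5)c4)cc(=O)c3c2OCc2ccccc2)c(OC)c1 | intermediate
22 | 2-[4-(benzyloxy)phenyl]-5,7-dimethoxy-3-(5,7,3',4'-tetra-O-benzylluteolin-6-yl)-4H-chromen-4-one | COc1cc(OC)c2c(=O)c(-c3c(OCc4ccccc4)cc4oc(-c5ccc(OCc6ccccc6)c(OCc6ccccc6)c5)cc(=O)c4c3OCc3ccccc3)c(-c3ccc(OCc4ccccc4)cc3)oc2c1 | intermediate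
23 | CNP0200311.0 | COc1cc(O)c2c(=O)c(-c3c(O)cc4oc(-c5ccc(O)c(O)c5)cc(=O)c4c3O)c(-c3ccc(O)cc3)oc2c1 | target

**Step count**
Total steps: 14.
Longest linear sequence: 10 steps from luteolin (steps 1–6, 10, 12, 13, 14).

**Steps most likely to fail**

(a) Step 10.
- What may go wrong: proton transfer to the aryl anion may outrun the acyl shift, so the reaction stops at plain O-arylation. The proton could come from unreacted acid, from bifluoride, or through a six-membered transition state from the acidic benzylic CH2 of the transient aryl ester. A second arylation of the product phenoxide by excess aryne is a minor risk.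
- Fallback: it sets out from 12 and 9 and returns at 17, forming the C4a–C4 bond by carbonyl addition instead.
- Bromophenol 12 is protected (MOMCl, i-Pr2NEt, CH2Cl2) as 2-bromo-1,5-dimethoxy-3-(methoxymethoxy)benzene F1.
- Bromine–lithium exchange (n-BuLi, THF, −78 °C) gives [2,4-dimethoxy-6-(methoxymethoxy)phenyl]lithium F2. At −78 °C this should add to aldehyde 9 much faster than to the vinylogous ester carbonyl of the pyranone, giving racemic 1-[2,4-dimethoxy-6-(methoxymethoxy)phenyl]-2-(5,7,3',4'-tetra-O-benzylluteolin-6-yl)ethanol F3.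
- Dess–Martin oxidation gives 1-[2,4-dimethoxy-6-(methoxymethoxy)phenyl]-2-(5,7,3',4'-tetra-O-benzylluteolin-6-yl)ethanone F4.
- HCl in MeOH–THF at room temperature removes the acetal without touching the benzyl ethers and delivers 17.

(b) Step 13.
- What may go wrong: crowding at the enolate carbon, which carries an aryl group with two ortho benzyloxy substituents, may slow the O→C aroyl shift. Ester cleavage or simple return of starting material would then compete.
- Fallback: it sets out from 17, bypasses steps 11–13 and returns at 22.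
- Ketone 17 is condensed with commercial 4-(benzyloxy)benzaldehyde (piperidine, toluene, Dean–Stark). Knoevenagel-type condensation at the activated CH2 and oxa-Michael closure by the phenol give 2-[4-(benzyloxy)phenyl]-5,7-dimethoxy-3-(5,7,3',4'-tetra-O-benzylluteolin-6-yl)chroman-4-one F5 (racemic mixture of diastereomers).
- Dehydrogenation with DDQ in 1,4-dioxane at reflux removes both stereocentres and gives 22.

(c) Step 14.
- What may go wrong: partly cleaved boron phenoxides may precipitate before the chelated methyl ether is attacked, leaving the demethylation incomplete. Friedel–Crafts re-benzylation of the phloroglucinol-type rings may occur if cation trapping is too slow.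
- Fallback: it sets out from 22 and returns at 23, splitting the task into a chelation-controlled cleavage in homogeneous solution and a neutral hydrogenolysis.
- MgI2·OEt2 in THF–toluene at 80 °C cleaves only the two ethers peri to a carbonyl group (5-OMe and 5″-OBn). This gives 2-[4-(benzyloxy)phenyl]-5-hydroxy-7-methoxy-3-(7,3',4'-tri-O-benzylluteolin-6-yl)-4H-chromen-4-one F6.
- H2 (1 atm) over Pd/C in THF–MeOH removes the remaining four benzyl groups to give 23.

**Further compounds**
F1 | step 10 | 2-bromo-1,5-dimethoxy-3-(methoxymethoxy)benzene | COCOc1cc(OC)cc(OC)c1Br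
F2 | step 10 | [2,4-dimethoxy-6-(methoxymethoxy)phenyl]lithium | [Li]c1c(OC)cc(OC)cc1OCOC
F3 | step 10 | 1-[2,4-dimethoxy-6-(methoxymethoxy)phenyl]-2-(5,7,3',4'-tetra-O-benzylluteolin-6-yl)ethanol (racemic) | COCOc1cc(OC)cc(OC)c1C(O)Cc1c(OCc2ccccc2)cc2oc(-c3ccc(OCc4ccccc4)c(OCc4ccccc4)c3)cc(=O)c2c1OCc1ccccc1
F4 | step 10 | 1-[2,4-dimethoxy-6-(methoxymethoxy)phenyl]-2-(5,7,3',4'-tetra-O-benzylluteolin-6-yl)ethanone | COCOc1cc(OC)cc(OC)c1C(=O)Cc1c(OCc2ccccc2)cc2oc(-c3ccc(OCc4ccccc4)c(OCc4ccccc4)c3)cc(=O)c2c1OCc1ccccc1
F5 | step 13 | 2-[4-(benzyloxy)phenyl]-5,7-dimethoxy-3-(5,7,3',4'-tetra-O-benzylluteolin-6-yl)chroman-4-one (racemic, diastereomer mixture) | COc1cc(OC)c2c(c1)OC(c1ccc(OCc3ccccc3)cc1)C(c1c(OCc3ccccc3)cc3oc(-c4ccc(OCc5ccccc5)c(OCc5ccccc5)c4)cc(=O)c3c1OCc1ccccc1)C2=O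
F6 | step 14 | 2-[4-(benzyloxy)phenyl]-5-hydroxy-7-methoxy-3-(7,3',4'-tri-O-benzylluteolin-6-yl)-4H-chromen-4-one | COc1cc(O)c2c(=O)c(-c3c(OCc4ccccc4)cc4oc(-c5ccc(OCc6ccccc6)c(OCc6ccccc6)c5)cc(=O)c4c3O)c(-c3ccc(OCc4ccccc4)cc3)oc2c1
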